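(The numbers in the tables are simulated for substances that don't exist, noise included.)

Count the Q before you count the minutes. You asked for a quick number on theta, zeta and delta, and this is what we have:

| flask | Z | Q | remark | time |
|---|---|---|---|---|
| blue | 0.067 M | 0.060 M | run made earlier |  |
| theta | 0.10 M | 0.0600 M |  | 2.0 min |
| zeta | 0.10 M | 0.200 M |  | 2.0 min |
| delta | 0.10 M | 0.600 M |  | 2.0 min |

blue run (percent of the Z charged)

| time / s | J / % | Z / % |
|---|---|---|
| 10.0 | 32.2 | 67.0 |
| 20.0 | 50.7 | 49.6 |
| 30.0 | 60.3 | 39.3 |
| 50.0 | 72.3 | 27.8 |
| 80.0 | 80.7 | 19.0 |

(scatter of a reading: 0.5 percentage points)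

- the earlier runs were read with a standard deviation of 0.5 percentage points
- "hardly changes" means that all values lie within two and a half points (for a concentration: within two and a half percent of the largest)

1. amount of J at the end, in percent of the Z charged for theta, zeta, delta, in this order
2. how that number moves from the first to the last of them (falls all the way / rises all the way / rises, then falls / hardly changes / falls, then rises)

Assume one Q per J, and let the ceiling C be the Q charged over the Z charged: 60.0 % in theta, 200 % in zeta, 600 % in delta. Theta has less Q than Z, so Q is its limiting reagent.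

The blue run shows how fast unspent Q goes. Its ceiling is 89.6 %, and J reads 17 percentage points below it at 50.0 s and 8.9 points below it at 80.0 s. That gives a half-life of about 31.2 s, as a reading. At its ceiling theta still holds 0.0400 M of Z, more than the 0.0186 M blue held at the start of that stretch, so if Z speeds this up, the half-life is on the long side.

In 2.0 min theta gets 3.85 half-lives, so I commit to 55.8 % for theta. In zeta and delta C stands above 100%, so Z limits, and I expect J near 100%.

Your forecast is flat: 48 %, 48 %, 48 %, hardly changes, on the ground that “So the rate looks second order in Z and about zero order in Q.” My reckoning parts from it: 55.8 % against 48 % for theta, and near 100% against 48 % for zeta and 48 % for delta.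

The flasks gave 59.3 %, 94.9 %, 76.7 %: rises, then falls.

    Q + J → G (k = 0.00460 M⁻¹ s⁻¹)
    Z + Q → J, rate k2*[Z]^0.5*[Q] (k = 0.190 M⁻⁰·⁵ s⁻¹)

Theta ended with J at 59.3 % under C of 60.0 %, and Q at 0.611 % of its own charge. At 2.00 min in theta, Z + Q to J used Q 140 times as fast as Q + J to G, and the half-life of J in theta by Q + J to G alone, the other concentrations as charged, was 42 min, longer than the 2.0 min of the run. In zeta C is 200 %, above 100%, and at 2.00 min Z stood at 0 %, J at 94.9 % and G at 5.07 %.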